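The pyranone ring C is cut at C4–C4a and O1–C2. The cut exploits the A ring: C4a is ortho to C8a (bearing O1) and to the oxygenated C5, and para to the oxygenated C7. The two equivalent CH carbons of 2,6-dimethoxyhydroquinone have exactly this environment, and its hindered hydroxyl ends up as the free 6-OH. One solvent-free thermal operation joins this hydroquinone to an ethyl aroylacetate carrying the B ring in its 4-benzyloxy-2,5-dimethoxyphenyl form, making both bonds and ring C. The precursor pair is therefore a symmetric diphenol plus a β-keto ester, and a single Lewis-acid deprotection finishes the synthesis.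

Key step: step 5

Remark: the target has no stereocentre and is achiral, so the requirement of a single enantiomer sets no stereochemical task.

Step 1
Reactants: 1 2,5-dimethoxyphenol; 2 benzyl bromide
Product: 3 2-(benzyloxy)-1,4-dimethoxybenzene
Conditions: BnBr, K2CO3, DMF, rt
Reagents that add atoms: benzyl bromide 2, BrCc1ccccc1
Why: Williamson ether synthesis, in which the phenoxide of 1 is the only nucleophile present and benzyl bromide is a reactive SN2 partner.

Step 2
Reactants: 3 2-(benzyloxy)-1,4-dimethoxybenzene; 4 acetyl chloride
Product: 5 1-[4-(benzyloxy)-2,5-dimethoxyphenyl]ethan-1-one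
Conditions: AcCl, SnCl4, CH2Cl2, −20 to 0 °C
Reagents that add atoms: acetyl chloride 4, CC(=O)Cl
Why: Friedel–Crafts acylation, which should occur at C5 of 3 because this carbon is para to the benzyloxy group and ortho to a methoxy group (the site at which 1,2,4-trialkoxybenzenes are acylated), while C3 is flanked by two alkoxy groups and C6 has only one ortho donor; the mild Lewis acid at low temperature should leave the benzyl ether and the methyl ether next to the new carbonyl intact.

Step 3
Reactants: 5 1-[4-(benzyloxy)-2,5-dimethoxyphenyl]ethan-1-one; 6 diethyl carbonate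
Product: 7 ethyl 3-[4-(benzyloxy)-2,5-dimethoxyphenyl]-3-oxopropanoate
Conditions: NaH, (EtO)2CO, toluene, 100 °C; then AcOH
Reagents that add atoms: diethyl carbonate 6, CCOC(=O)OCC
Why: Crossed Claisen condensation of the methyl ketone enolate with the non-enolisable carbonate, driven to completion by irreversible deprotonation of the β-keto ester formed.

Step 4
Reactants: 8 2,6-dimethoxy-1,4-benzoquinone
Product: 9 2,6-dimethoxybenzene-1,4-diol
Conditions: Na2S2O4, EtOAc/H2O, rt, under Ar; used at once
Reagents that add atoms: none
Why: Dithionite reduction of a 1,4-benzoquinone to its hydroquinone, a standard two-electron reduction that touches nothing else in 8; the product is kept under argon because it re-oxidises in air.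

Step 5
Reactants: 9 2,6-dimethoxybenzene-1,4-diol; 7 ethyl 3-[4-(benzyloxy)-2,5-dimethoxyphenyl]-3-oxopropanoate
Product: 12 2-[4-(benzyloxy)-2,5-dimethoxyphenyl]-6-hydroxy-5,7-dimethoxy-4H-chromen-4-one, via aroylketene 10 (not isolated), via hydroxyaryl diketone 11 (not isolated)
Conditions: neat melt, 9 (1.5 equiv), Ar stream, 240 °C
Reagents that add atoms: none
Why: On heating, keto ester 7 should lose ethanol to give aroylketene 10, which acylates hydroquinone 9 at C3, either directly or by O-acylation of the unhindered C4 hydroxyl followed by a thermal Fries-type acyl shift, to give diketone 11 (bond C4–C4a). The C4 hydroxyl then adds to the B-ring carbonyl of 11 in a 6-exo-trig closure (bond O1–C2), and loss of water completes the pyranone. The closest known reaction type is the Mentzer pyrone synthesis, the acid-free thermal condensation of electron-rich phenols with aroylacetic esters to give flavones. No stereocentre is formed. The step needs chromone and not coumarin formation, which the neutral ketene pathway should secure because the arene attacks the ketene carbon and never an acid-activated ketone; it also needs a single regiochemistry, which the mirror symmetry of 9 secures because C3 and C5 are equivalent and each has the C4 hydroxyl as its only ortho hydroxyl. The hydroxyl between the two methoxy groups is shielded, and any ester formed there should revert to the ketene at this temperature.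

Step 6
Reactants: 12 2-[4-(benzyloxy)-2,5-dimethoxyphenyl]-6-hydroxy-5,7-dimethoxy-4H-chromen-4-one
Product: 13 5,6-dihydroxy-2-(4-hydroxy-2,5-dimethoxyphenyl)-7-methoxy-4H-chromen-4-one
Conditions: BCl3 (5 equiv), pentamethylbenzene (3 equiv), CH2Cl2, −78 to 0 °C; then H2O
Reagents that add atoms: none
Why: Lewis-acid ether cleavage in which BCl3 removes the benzyl group at low temperature (pentamethylbenzene traps the benzyl cation) and, held in a six-membered chelate between the C4 carbonyl and the peri 5-methoxy oxygen, cleaves only that methyl ether, whereas the non-chelated methyl ethers at C7, C2' and C5' should survive at or below 0 °C.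

Compound list
1 | 2,5-dimethoxyphenol | COc1ccc(OC)c(O)c1 | starting material
2 | benzyl bromide | BrCc1ccccc1 | starting material
3 | 2-(benzyloxy)-1,4-dimethoxybenzene | COc1ccc(OC)c(OCc2ccccc2)c1 | intermediate
4 | acetyl chloride | CC(=O)Cl | starting material
5 | 1-[4-(benzyloxy)-2,5-dimethoxyphenyl]ethan-1-one | CC(=O)c1cc(OC)c(OCc2ccccc2)cc1OC | intermediate
6 | diethyl carbonate | CCOC(=O)OCC | starting material
7 | ethyl 3-[4-(benzyloxy)-2,5-dimethoxyphenyl]-3-oxopropanoate | CCOC(=O)CC(=O)c1cc(OC)c(OCc2ccccc2)cc1OC | intermediate
8 | 2,6-dimethoxy-1,4-benzoquinone | COC1=CC(=O)C=C(OC)C1=O | starting material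
9 | 2,6-dimethoxybenzene-1,4-diol | COc1cc(O)cc(OC)c1O | intermediate
10 | 3-[4-(benzyloxy)-2,5-dimethoxyphenyl]prop-1-ene-1,3-dione (aroylketene) | COc1cc(OCc2ccccc2)c(OC)cc1C(=O)C=C=O | intermediate (not isolated)
11 | 1-[4-(benzyloxy)-2,5-dimethoxyphenyl]-3-(3,6-dihydroxy-2,4-dimethoxyphenyl)propane-1,3-dione | COc1cc(O)c(C(=O)CC(=O)c2cc(OC)c(OCc3ccccc3)cc2OC)c(OC)c1O | intermediate (not isolated)
12 | 2-[4-(benzyloxy)-2,5-dimethoxyphenyl]-6-hydroxy-5,7-dimethoxy-4H-chromen-4-one | COc1cc2oc(-c3cc(OC)c(OCc4ccccc4)cc3OC)cc(=O)c2c(OC)c1O | intermediate
13 | 5,6-dihydroxy-2-(4-hydroxy-2,5-dimethoxyphenyl)-7-methoxy-4H-chromen-4-one | COc1cc(-c2cc(=O)c3c(O)c(O)c(OC)cc3o2)c(OC)cc1O | target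

Total step count: 6
Longest linear sequence: 5 steps (steps 1, 2, 3, 5, 6)

Steps most likely to fail

1. Step 5. The melt may stall at O-acylation without the acyl shift to carbon. The hydroquinone may oxidise or char at 240 °C, a Pechmann-type closure to the 4-arylcoumarin may compete, or the benzyl group may be lost thermally. The fallback builds the same two bonds stepwise under basic conditions; it sets out from 9 and 5 and returns at 12 by way of 11.
   - Hydroquinone 9 would be C-acetylated at its only type of ring CH (AcOH, BF3·OEt2, 90 °C) to give 1-(3,6-dihydroxy-2,4-dimethoxyphenyl)ethan-1-one F1.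
   - Ketone 5 would be degraded by hypochlorite haloform oxidation to 4-(benzyloxy)-2,5-dimethoxybenzoic acid F2 and converted with oxalyl chloride and catalytic DMF into 4-(benzyloxy)-2,5-dimethoxybenzoyl chloride F3.
   - The lithium polyanion of F1 (LiHMDS, about 4 equiv, THF, −78 °C) would be C-aroylated at the enolate carbon by F3 to give diketone 11, now isolated.
   - Cyclodehydration of 11 (catalytic TsOH, toluene, reflux) would give 12.

2. Step 6. The Lewis acid may also demethylate a non-chelated ether next to a newly formed aryloxyboron group (C7 or C5'), may leave the 5-methyl ether partly uncleaved, or may let the benzyl cation alkylate an electron-rich ring. The fallback separates the two deprotections with orthogonal methods; it sets out from 12 and returns at 13.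
   - Hydrogenolysis of 12 (H2, Pd/C, EtOAc/MeOH, rt) would give 6-hydroxy-2-(4-hydroxy-2,5-dimethoxyphenyl)-5,7-dimethoxy-4H-chromen-4-one F4.
   - Chelation-controlled 5-O-demethylation of F4 with anhydrous AlCl3 in MeCN would give 13.

3. Step 2. The Lewis acid may cleave the benzyl ether or the methyl ether ortho to the new carbonyl, or acylation may be unselective among the ring positions. The fallback avoids acylium chemistry and also bypasses step 3; it sets out from 3 and returns at 7.
   - Vilsmeier–Haack formylation of 3 (POCl3, DMF, 0 to 70 °C; aqueous NaOAc), para to the benzyloxy group, would give 4-(benzyloxy)-2,5-dimethoxybenzaldehyde F5.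
   - Roskamp homologation of F5 (ethyl diazoacetate, catalytic SnCl2, CH2Cl2, rt) would give keto ester 7 directly.

Further compounds
F1 | step 5 | 1-(3,6-dihydroxy-2,4-dimethoxyphenyl)ethan-1-one | CC(=O)c1c(O)cc(OC)c(O)c1OC
F2 | step 5 | 4-(benzyloxy)-2,5-dimethoxybenzoic acid | COc1cc(OCc2ccccc2)c(OC)cc1C(=O)O
F3 | step 5 | 4-(benzyloxy)-2,5-dimethoxybenzoyl chloride | COc1cc(OCc2ccccc2)c(OC)cc1C(=O)Cl
F4 | step 6 | 6-hydroxy-2-(4-hydroxy-2,5-dimethoxyphenyl)-5,7-dimethoxy-4H-chromen-4-one | COc1cc2oc(-c3cc(OC)c(O)cc3OC)cc(=O)c2c(OC)c1O
F5 | step 2 | 4-(benzyloxy)-2,5-dimethoxybenzaldehyde | COc1cc(OCc2ccccc2)c(OC)cc1C=O
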